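## Analysis of the target

The target is a daucane-type hydroazulene: a cyclopentane (C1–C5) fused along C1–C5 to a cycloheptenone (C1, C5–C10), with the C6 oxygen esterified by 4-methoxybenzoic acid. In the numbering used throughout, C1 is the methyl-bearing quaternary fusion carbon, C2 and C3 are methylenes, C4 is the tertiary carbinol carrying isopropyl, C5 is the fusion methine, C6 the ester carbinol, C7 a methylene, C8=C9 the methyl-substituted enone double bond and C10 the ketone. The four contiguous stereocentres are (1S,4R,5S,6S) in this numbering. Calling α the face of the C1 methyl, the ring fusion is trans (H5 is β), the C4 hydroxyl is α (isopropyl β) and the C6 acyloxy group is β, cis to H5. The sensitive groups are the δ-acyloxy enone (base can expel 4-methoxybenzoate through the C7 dienolate), the tertiary alcohol (strong acid dehydrates it) and the ester (no organometallic reagent may follow its introduction). The difficulty is a quaternary centre flanked by a ketone and by three further stereocentres on a flexible seven-membered ring, with nothing outside the bicycle to relay stereochemistry. The plan rests on one feature: with C5 and C10 both written as carbonyls, C1 is the prochiral centre of a 2,2-disubstituted cycloheptane-1,3-dione, and C4–C5, with C4 as carbonyl and C5 as carbinol, is the bond of an acyloin. One enantioselective differentiation of two carbonyl groups therefore fixes C1 and closes ring C1–C5 at once.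

## Retrosynthetic reasoning

**25 ⇒ 23.** The C8=C9 double bond is made last. Once it exists the C6 ester is δ to the carbonyl and any base can eliminate it, so the enone is released from the silyl enol ether 23 by a neutral palladium-mediated oxidation. Only hydrolysis of a tertiary silyl ether (24) follows.

**23 ⇒ 21 + 22.** The C8–CH3 bond is cut as a methyl cuprate made from 22. C8 is the β-carbon of the simpler enone 21, and silyl trapping of the enolate gives directly the enol ether needed for the last step.

**21 ⇒ 20.** The C8–C9 unsaturation comes from dehydrogenation of the C10 ketone. C1 is quaternary, so C9 is the only enolisable position and no regiochemical question arises.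

**20 ⇒ 18 + 19.** The ester C–O bond is cut before the enone is built. The 4-methoxybenzoate then protects O6 through the last three steps and no separate protecting-group pair is needed. In 18 only the secondary C6 hydroxyl can be acylated.

**18 ⇒ 17 ⇒ 15 + 16.** The C4–isopropyl bond is cut at the trans-fused ketone 15. There the C1 methyl is axial on the α face and 1,3 to C4, so the reagent must enter from the β face, which leaves the hydroxyl α as required. The bond is deliberately not made at the enone stage 8 for two reasons:
- with C5 trigonal, C10 and the methyl flank C4 from the two faces in near mirror-image positions, so the facial outcome could not be predicted;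
- a β-isopropyl group would then sit on the face from which C5=C6 has to be hydroborated.

**15 ⇒ 14 ⇒ 13 ⇒ 12.** These are adjustments of oxidation level and protection: the C4 ketone from the C4 alcohol, with O6 carried as a silyl ether that is inert to the organocerium reagent and falls off later together with the C10 ketal.

**12 ⇒ 10.** The C5–H and C6–O bonds are cut together as a hydroboration of C5=C6. Both centres arise in one syn addition, so their relative configuration is fixed by mechanism, and only the face has to be controlled. In 10 the α face carries both the C1 methyl and the C4 silyloxy group.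

**10 ⇒ 9 ⇒ 8.** The C4 silyloxy group is a temporary stereocentre. It is set by reagent-controlled reduction of enone 8, because the substrate cannot be trusted to differentiate the faces of C4, and it is erased again in 15.

**8 ⇒ 7.** C10 must be masked before any hydride or organometallic reagent is used. In 7 it is the only saturated ketone, so it can be ketalised selectively next to the enone.

**7 ⇒ 6.** C5=C6 comes from dehydration of the tertiary ketol 6. Only C6 offers β-hydrogens, and the elimination also removes the cis ring fusion that the ring closure necessarily produces.

**6 ⇒ 5.** This is the key disconnection of C4–C5, an acyloin bond formed by carbene-catalysed addition of the aldehyde carbon to one of two enantiotopic ring carbonyls. It gives ring C1–C5 and the quaternary centre C1 in one catalytic step from an achiral precursor.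

**5 ⇒ 3 + 4 and 3 ⇒ 1 + 2.** The C1–C2 bond is cut as a Michael addition to 4 and the C1–CH3 bond as a C-methylation with 2. The risk of the route is thereby concentrated in the key step.

## Alternatives that were turned down

**Alternative 1:** One-carbon ring expansion of a trans-hydrindanone. C9 is removed in the retron, so that C8 and C10 are directly bonded in a six-membered ring. Forward, the silyl enol ether A1 is cyclopropanated by a zinc carbenoid, and oxidative opening of the internal cyclopropane bond with a ferric salt followed by elimination gives the cycloheptenone A2.
- For: all stereocentres would be set on a rigid 5–6 system, and the C8-methyl enone appears in one operation. On that point it is stronger than the chosen endgame (steps 15–17).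
- Against: A1 is a fully substituted enol ether next to the quaternary C1, hard to cyclopropanate, and its three silyl ethers must survive a Lewis-acidic oxidant. The hydrindanone behind A1 has its ketone in the six-membered ring next to the quaternary carbon and an oxygen on the five-membered ring, a pattern not delivered by the classical proline annulation, so absolute control and step count are both open.
- Comparison: the chosen route gives up the one-step enone but has the seven-membered ring from the first step and sets C1 catalytically in step 3.

**Alternative 2:** Three-component conjugate alkenylation–aldol on a cyclopentenone. C1–C10 and C5–C6 are cut. Forward, copper-catalysed addition of the α-silylvinylaluminium reagent A4 to 3-methylcyclopent-2-enone A3 creates the quaternary C1, and the aluminium enolate is trapped by aldehyde A5 to give aldol A6.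
- For: it is more convergent than the chosen route, assembling C1, C5 and C6 and most of the carbons in one flask. The trans relation between the C1 vinyl group and the C5 side chain follows from anti attack on the enolate.
- Against: the carbinol centre C6 depends on an aldol with an unbranched aldehyde, where simple diastereoselection is weak. A6 is a β-hydroxy ketone that must take isopropyl at C4 without retro-aldol or elimination. The seven-membered ring is still open, and closing it by condensation of the unmasked C10 and C8 ketones competes with five-membered aldol modes.
- Comparison: the chosen route offers a closed bicycle from step 3, on which each later centre is set by a rigid-ring argument.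

**Alternative 3:** Tethered oxyallyl cation (4+3) cycloaddition. C1–C5 and C8–C9 are cut. Forward, ionisation of the α-chloro ketone A7 gives an oxyallyl cation that adds across its own (E,E)-diene to form both rings, giving A8.
- For: it is the shortest way to the skeleton and stronger than the chosen route in step economy up to the bicycle. The C4 carbinol is already present.
- Against: the trans fusion and the facial sense at C1 and C5 depend on a remote tertiary silyl ether in a cycloaddition whose fusion selectivity with three-atom tethers is not dependable. The double bond is born at C6=C7, so C6 must then be oxygenated regioselectively between two secondary alkene carbons and the unsaturation moved to C8=C9. The enantiopure tertiary carbinol in A7 needs its own asymmetric synthesis.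
- Comparison: the chosen route is longer but gives each stereocentre an identifiable control element and places the C6 oxygen unambiguously.

Key step: step 3

Assumption: the enantiomer of the aminoindanol triazolium salt is chosen to deliver 6.

## Route

Step 1
Reactants: 1 cycloheptane-1,3-dione; 2 iodomethane
Product: 3 2-methylcycloheptane-1,3-dione
Conditions: MeI (1.0 equiv), K2CO3, acetone, 56 °C
Reagents that add atoms: iodomethane (2), CI
Why: C-Alkylation of the 1,3-diketone enolate at the only doubly activated carbon; one equivalent of iodomethane limits dimethylation.

Step 2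
Reactants: 3 2-methylcycloheptane-1,3-dione; 4 acrolein
Product: 5 3-(1-methyl-2,7-dioxocycloheptyl)propanal
Conditions: acrolein (1.5 equiv), Et3N (0.1 equiv), EtOAc, 25 °C
Reagents that add atoms: acrolein (4), C=CC=O
Why: Amine-catalysed Michael addition of the tertiary dicarbonyl carbon to acrolein; the new quaternary carbon is prochiral, so no stereochemistry is at stake.

Step 3
Reactants: 5 3-(1-methyl-2,7-dioxocycloheptyl)propanal
Product: 6 cis-fused ketol (3aS,8aR)-8a-hydroxy-3a-methyloctahydroazulene-1,4-dione (route numbering: 5α-hydroxy, 1α-methyl, ketones at C4 and C10)
Conditions: cis-2-(pentafluorophenyl)-5a,10b-dihydro-4H,6H-indeno[2,1-b][1,2,4]triazolo[4,3-d][1,4]oxazin-2-ium tetrafluoroborate (10 mol %, in the antipode that leads to 6), Et3N (10 mol %), CH2Cl2, 25 °C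
Reagents that add atoms: none
Why: The triazolylidene freed by the amine adds to the aldehyde carbon C4 and, after proton transfer, gives the Breslow enaminol, an acyl anion equivalent; this attacks the ring carbonyl C5, the alkoxide is protonated and the carbene is expelled, leaving the C4 ketone. The closest known reaction type is the carbene-catalysed intramolecular crossed aldehyde–ketone benzoin reaction used to desymmetrise 2,2-disubstituted cyclic 1,3-diketones. The cyclopentane closes in a 5-exo-trig mode (C4 onto the C5 carbonyl, its oxygen outside the new ring). C1 is set by the choice between the two enantiotopic carbonyls, which is made by the aminoindanol backbone and the N-aryl group of the catalyst. C5 is set by the tether: the three-carbon chain can reach a ring carbonyl only from its own side of the seven-membered ring, so the hydroxyl comes out cis to the C1 methyl, and this cis fusion is erased in step 4. The step needs umpolung to outrun base-induced aldol addition of a ring enolate to the aldehyde, which the weak amine base and the acidic N-pentafluorophenyl triazolium salt secure, and it should be stopped before retro-benzoin equilibration erodes the enantiomeric purity.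

Step 4
Reactants: 6 cis-fused ketol
Product: 7 enedione (1α-methyl hydroazulene with C5=C6, ketones at C4 and C10)
Conditions: methyl N-(triethylammoniosulfonyl)carbamate (Burgess reagent), toluene, 60 °C
Reagents that add atoms: none
Why: Burgess dehydration by syn elimination of the sulfamate ester; C6 carries the only β-hydrogens (C1 is quaternary, C4 a carbonyl), so C5=C6 conjugated with the C4 ketone is the single possible alkene.

Step 5
Reactants: 7 enedione
Product: 8 enone ketal (C10 1,3-dioxolane of 7)
Conditions: 1,2-bis(trimethylsilyloxy)ethane, TMSOTf (5 mol %), CH2Cl2, −78 to −20 °C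
Reagents that add atoms: 1,2-bis(trimethylsilyloxy)ethane, C[Si](C)(C)OCCO[Si](C)(C)C
Why: Noyori ketalisation; the saturated C10 ketone reacts while the conjugated, less electrophilic C4 carbonyl does not, the same selectivity by which the saturated carbonyl of the Wieland–Miescher ketone is ketalised next to its quaternary carbon.

Step 6
Reactants: 8 enone ketal
Product: 9 (4S)-allylic alcohol (4α-hydroxy, C5=C6, C10 dioxolane)
Conditions: (R)-1-methyl-3,3-diphenyltetrahydro-1H,3H-pyrrolo[1,2-c][1,3,2]oxazaborole (20 mol %), catecholborane, toluene, −78 °C
Reagents that add atoms: none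
Why: Corey–Bakshi–Shibata reduction, 1,2-selective on enones; with the alkylidene carbon C5 as the large and the C3 methylene as the small group, the Corey model predicts hydride delivery to the β face by the (R)-catalyst, giving the α-hydroxyl under reagent control.

Step 7
Reactants: 9 (4S)-allylic alcohol
Product: 10 4α-triethylsilyl ether of 9
Conditions: TESCl, imidazole, DMF, 0 to 25 °C
Reagents that add atoms: chlorotriethylsilane, CC[Si](Cl)(CC)CC
Why: Standard silylation of a secondary allylic alcohol; the triethylsilyl group is the α-face shield for step 8 and can later be removed in the presence of a tert-butyldimethylsilyl ether.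

Step 8
Reactants: 10 4α-triethylsilyl ether
Product: 12 trans-fused 6β-alcohol (5β-H, 6β-hydroxy, 4α-triethylsilyloxy, C10 dioxolane), via C6 alkylborane 11 (not isolated)
Conditions: BH3·THF (3 equiv), THF, 0 to 25 °C; then NaOH (3 M aq), H2O2 (30%), 0 °C
Reagents that add atoms: borane–tetrahydrofuran, B.C1CCOC1 (boron only in 11); hydrogen peroxide, OO
Why: Hydroboration–oxidation: boron goes to the less substituted C6 and hydrogen to C5 in one syn addition, and oxidation proceeds with retention, so H5 and O6 end on the same face. The α face of C5=C6 carries both the C1 methyl and the C4 triethylsilyloxy group, so the borane is expected from the β face, giving the trans fusion and the 6β-hydroxyl.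

Step 9
Reactants: 12 trans-fused 6β-alcohol
Product: 13 6β-tert-butyldimethylsilyl ether of 12
Conditions: TBSCl, imidazole, DMAP (cat.), DMF, 40 °C
Reagents that add atoms: tert-butylchlorodimethylsilane, CC(C)(C)[Si](C)(C)Cl
Why: Silylation of the equatorial secondary hydroxyl gives an ether inert to the organocerium reagent of step 12 and cleaved by acid together with the dioxolane in step 13.

Step 10
Reactants: 13 bis-silyl ether
Product: 14 4α-alcohol (6β-tert-butyldimethylsilyloxy, C10 dioxolane)
Conditions: HF·pyridine, pyridine, THF, 0 °C
Reagents that add atoms: none
Why: Buffered hydrogen fluoride–pyridine cleaves a secondary triethylsilyl ether much faster than a secondary tert-butyldimethylsilyl ether and leaves the dioxolane alone.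

Step 11
Reactants: 14 4α-alcohol
Product: 15 trans-fused C4 ketone (5β-H, 6β-tert-butyldimethylsilyloxy, C10 dioxolane)
Conditions: Dess–Martin periodinane, NaHCO3, CH2Cl2, 0 to 25 °C
Reagents that add atoms: none
Why: Dess–Martin oxidation under bicarbonate buffer; the neutral conditions avoid epimerisation at C5 and β-elimination of the C6 silyloxy group.

Step 12
Reactants: 15 trans-fused C4 ketone; 16 isopropylmagnesium chloride
Product: 17 tertiary alcohol (4α-hydroxy-4β-isopropyl, 6β-tert-butyldimethylsilyloxy, C10 dioxolane)
Conditions: iPrMgCl (3 equiv), CeCl3 (anhydrous, 3 equiv), THF, −78 to −40 °C; then NH4Cl (aq)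
Reagents that add atoms: isopropylmagnesium chloride (16), CC(C)[Mg]Cl
Why: 1,2-Addition of an organocerium reagent (Imamoto conditions), nucleophilic but weakly basic, so that enolisation and β-hydride reduction are held back. In the trans-fused ketone the axial C1 methyl closes the α face of C4, so isopropyl enters from the β face next to H5 and the hydroxyl is left α.

Step 13
Reactants: 17 tertiary alcohol
Product: 18 keto diol (4α,6β-dihydroxy-4β-isopropyl-1α-methyl-5β-H hydroazulen-10-one)
Conditions: HCl (2 M aq), THF, 25 °C
Reagents that add atoms: water, O
Why: Aqueous acid hydrolyses the dioxolane (the C10 oxygen now comes from water) and the secondary silyl ether in one operation; the tertiary alcohol tolerates dilute acid at this temperature.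

Step 14
Reactants: 18 keto diol; 19 4-methoxybenzoyl chloride
Product: 20 6β-(4-methoxybenzoate) of 18
Conditions: 4-MeOC6H4COCl, pyridine, DMAP (cat.), CH2Cl2, 25 °C
Reagents that add atoms: 4-methoxybenzoyl chloride (19), COc1ccc(C(Cl)=O)cc1
Why: DMAP-catalysed acylation takes only the secondary C6 hydroxyl; the tertiary C4 hydroxyl, flanked by isopropyl and the ring fusion, is not acylated.

Step 15
Reactants: 20 keto ester
Product: 21 C8=C9 enone of 20
Conditions: 2-iodoxybenzoic acid (IBX, 1.5 equiv), DMSO, 65 °C
Reagents that add atoms: none
Why: Nicolaou dehydrogenation with IBX through the C9 enol; C1 is quaternary, so unsaturation can only enter at C8–C9, and the neutral oxidant leaves ester and tertiary alcohol alone.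

Step 16
Reactants: 21 enone; 22 methyllithium
Product: 23 bis(trimethylsilyl) compound (C9=C10 trimethylsilyl enol ether, 8-methyl as epimer mixture, 4α-trimethylsilyloxy, 6β-(4-methoxybenzoate))
Conditions: Me2CuLi (from MeLi and CuI, 3 equiv), TMSCl (6 equiv), THF, −78 °C; then Et3N, 0 °C
Reagents that add atoms: lithium dimethylcuprate (from methyllithium 22 and CuI), [Li+].C[Cu-]C; chlorotrimethylsilane, C[Si](C)(C)Cl
Why: Conjugate addition of a Gilman cuprate to the unhindered β-carbon C8, accelerated by chlorotrimethylsilane, which traps the enolate as the silyl enol ether and silylates the C4 alkoxide. The C8 configuration is irrelevant because C8 becomes trigonal in step 17.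

Step 17
Reactants: 23 bis(trimethylsilyl) compound
Product: 25 target, (1S,4R,5S,6S)-4-hydroxy-4-isopropyl-1,8-dimethyl-10-oxo-hydroazulen-8-en-6-yl 4-methoxybenzoate (route numbering), via C4 O-trimethylsilyl enone 24 (not isolated)
Conditions: Pd(OAc)2 (1.1 equiv), MeCN, 25 °C; then HCl (1 M aq), THF, 0 °C
Reagents that add atoms: none
Why: Saegusa–Ito oxidation: the silyl enol ether is palladated at C9 and β-hydride elimination from C8 gives the enone with the methyl on the double bond. The neutral conditions spare the δ-acyloxy enone, and brief dilute acid then frees the tertiary hydroxyl.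

## Compound list

1 | cycloheptane-1,3-dione | O=C1CCCCC(=O)C1 | starting material
2 | iodomethane | CI | starting material
3 | 2-methylcycloheptane-1,3-dione | CC1C(=O)CCCCC1=O | intermediate
4 | acrolein | C=CC=O | starting material
5 | 3-(1-methyl-2,7-dioxocycloheptyl)propanal | CC1(CCC=O)C(=O)CCCCC1=O | intermediate
6 | cis-fused ketol, (3aS,8aR)-8a-hydroxy-3a-methyloctahydroazulene-1,4-dione | C1CCCC(=O)[C@@]2(C)CCC(=O)[C@@]12O | intermediate
7 | enedione (C5=C6, ketones at C4 and C10, 1α-methyl) | C1CCC(=O)[C@@]2(C)CCC(=O)C2=C1 | intermediate
8 | enone ketal (C10 dioxolane of 7) | C1CCC3(OCCO3)[C@@]2(C)CCC(=O)C2=C1 | intermediate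
9 | (4S)-allylic alcohol (4α-hydroxy, C5=C6, C10 dioxolane) | C1CCC3(OCCO3)[C@@]2(C)CC[C@H](O)C2=C1 | intermediate
10 | 4α-triethylsilyl ether of 9 | C1CCC3(OCCO3)[C@@]2(C)CC[C@H](O[Si](CC)(CC)CC)C2=C1 | intermediate
11 | C6β alkylborane (5β-H), from 10 | B[C@H]1CCCC3(OCCO3)[C@@]2(C)CC[C@H](O[Si](CC)(CC)CC)[C@H]12 | intermediate
12 | trans-fused 6β-alcohol (4α-triethylsilyloxy, C10 dioxolane) | O[C@H]1CCCC3(OCCO3)[C@@]2(C)CC[C@H](O[Si](CC)(CC)CC)[C@H]12 | intermediate
13 | 6β-tert-butyldimethylsilyl ether of 12 | CC(C)(C)[Si](C)(C)O[C@H]1CCCC3(OCCO3)[C@@]2(C)CC[C@H](O[Si](CC)(CC)CC)[C@H]12 | intermediate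
14 | 4α-alcohol (6β-tert-butyldimethylsilyloxy, C10 dioxolane) | CC(C)(C)[Si](C)(C)O[C@H]1CCCC3(OCCO3)[C@@]2(C)CC[C@H](O)[C@H]12 | intermediate
15 | trans-fused C4 ketone (6β-tert-butyldimethylsilyloxy, C10 dioxolane) | CC(C)(C)[Si](C)(C)O[C@H]1CCCC3(OCCO3)[C@@]2(C)CCC(=O)[C@H]12 | intermediate
16 | isopropylmagnesium chloride | CC(C)[Mg]Cl | starting material
17 | tertiary alcohol (4α-hydroxy-4β-isopropyl, 6β-tert-butyldimethylsilyloxy, C10 dioxolane) | CC(C)(C)[Si](C)(C)O[C@H]1CCCC3(OCCO3)[C@@]2(C)CC[C@@](O)(C(C)C)[C@H]12 | intermediate
18 | keto diol (4α,6β-dihydroxy-4β-isopropyl, C10 ketone) | O[C@H]1CCCC(=O)[C@@]2(C)CC[C@@](O)(C(C)C)[C@H]12 | intermediate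
19 | 4-methoxybenzoyl chloride | COc1ccc(C(Cl)=O)cc1 | starting material
20 | 6β-(4-methoxybenzoate) of 18 | COc1ccc(C(=O)O[C@H]2CCCC(=O)[C@@]3(C)CC[C@@](O)(C(C)C)[C@H]23)cc1 | intermediate
21 | C8=C9 enone of 20 | COc1ccc(C(=O)O[C@H]2CC=CC(=O)[C@@]3(C)CC[C@@](O)(C(C)C)[C@H]23)cc1 | intermediate
22 | methyllithium | C[Li] | starting material
23 | bis(trimethylsilyl) compound (C9=C10 silyl enol ether, 8-methyl, 4α-trimethylsilyloxy) | COc1ccc(C(=O)O[C@H]2CC(C)C=C(O[Si](C)(C)C)[C@@]3(C)CC[C@@](O[Si](C)(C)C)(C(C)C)[C@H]23)cc1 | intermediate
24 | C4 O-trimethylsilyl ether of the target | COc1ccc(C(=O)O[C@H]2CC(C)=CC(=O)[C@@]3(C)CC[C@@](O[Si](C)(C)C)(C(C)C)[C@H]23)cc1 | intermediate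
25 | target CNP0301380.2 | COc1ccc(C(=O)O[C@H]2CC(C)=CC(=O)[C@@]3(C)CC[C@@](O)(C(C)C)[C@H]23)cc1 | target

## Step count and least certain steps

Total: 17 steps. Longest linear sequence: 17 steps (the route is linear from 1; compounds 2, 4, 16, 19 and 22 are bought).

**Step 3 (key step).** What may go wrong: poor discrimination between the two enantiotopic carbonyls of the conformationally mobile seven-membered dione, erosion of enantiomeric purity by retro-benzoin equilibration, or diversion of 5 into base-induced aldol addition of a ring enolate to the aldehyde. Fallback, from 5 back to the route at 9: reductive pinacol cyclisation of 5 with SmI2 in THF at −78 °C forms the same C4–C5 bond without base and gives the racemic cis-fused diol F1. Dess–Martin oxidation of its secondary C4 hydroxyl gives the racemic ketol F2, which is taken through the operations of steps 4 and 5 to the racemic enedione F3 and the racemic enone ketal F4. The oxazaborolidine reduction of step 6 then acts as the resolving step: reagent control should give the (4S)-alcohol from both enantiomers, that is 9 and its C1-epimeric diastereomer F5, which are separated by chromatography. At most half of the material is used, but the absolute configuration then comes from a reduction of dependable sense.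

**Step 8.** What may go wrong: attack of the borane on the α face, because the C10 dioxolane lies on the β side of C1 and may offset the shielding by methyl and silyloxy group; this would give the cis-fused isomer.

**Step 12.** What may go wrong: enolisation of 15 toward C5, followed by loss of the C6 silyloxy group by β-elimination or by epimerisation at C5, and reduction of the ketone by β-hydride transfer from the isopropyl reagent. Fallback, from 15 back at 17: the 2-propenyl cerium reagent (2-propenylmagnesium bromide, CeCl3, THF, −78 °C), which has no β-hydrogen to transfer and is less basic, should add from the same β face to give the isopropenyl carbinol F6. Hydrogenation of its 1,1-disubstituted double bond (H2, PtO2, EtOAc) gives 17.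

**Step 15.** What may go wrong: over-oxidation toward the dienone or loss of 4-methoxybenzoic acid at 65 °C, or sluggish enolisation of the hindered ketone. Fallback, from 20 back at 21: soft enolisation (TMSOTf, Et3N, CH2Cl2, 0 °C) gives the C9=C10 silyl enol ether with the C4 hydroxyl also silylated, F7. Pd(OAc)2 in MeCN at 25 °C gives the C4 O-silylated enone F8, and dilute HCl frees the tertiary hydroxyl to give 21.

## Further compounds

F1 | step 3 | racemic cis-fused 4,5-diol with C10 ketone (C4 epimers) | C1CCCC(=O)[C@@]2(C)CCC(O)[C@@]12O.C1CCCC(=O)[C@]2(C)CCC(O)[C@]12O
F2 | step 3 | racemic ketol (racemate of 6) | C1CCCC(=O)[C@@]2(C)CCC(=O)[C@@]12O.C1CCCC(=O)[C@]2(C)CCC(=O)[C@]12O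
F3 | step 3 | racemic enedione (racemate of 7) | C1CCC(=O)C2(C)CCC(=O)C2=C1
F4 | step 3 | racemic enone ketal (racemate of 8) | C1CCC3(OCCO3)C2(C)CCC(=O)C2=C1
F5 | step 3 | (1R,4S)-allylic alcohol, C1 epimer of 9 | C1CCC3(OCCO3)[C@]2(C)CC[C@H](O)C2=C1
F6 | step 12 | isopropenyl carbinol (4α-hydroxy-4β-(prop-1-en-2-yl), 6β-tert-butyldimethylsilyloxy, C10 dioxolane) | CC(C)(C)[Si](C)(C)O[C@H]1CCCC3(OCCO3)[C@@]2(C)CC[C@@](O)(C(C)=C)[C@H]12
F7 | step 15 | C9=C10 trimethylsilyl enol ether of 20 with 4α-trimethylsilyloxy | COc1ccc(C(=O)O[C@H]2CCC=C(O[Si](C)(C)C)[C@@]3(C)CC[C@@](O[Si](C)(C)C)(C(C)C)[C@H]23)cc1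
F8 | step 15 | C4 O-trimethylsilyl ether of 21 | COc1ccc(C(=O)O[C@H]2CC=CC(=O)[C@@]3(C)CC[C@@](O[Si](C)(C)C)(C(C)C)[C@H]23)cc1
A1 | alternative 1 | trimethylsilyl enol ether of the bis-silylated trans-hydrindanone (C8=C10) | CC(C)(C)[Si](C)(C)O[C@H]1CC(C)=C(O[Si](C)(C)C)[C@@]2(C)CC[C@@](O[Si](CC)(CC)CC)(C(C)C)[C@H]12
A2 | alternative 1 | bis-silylated bicyclic cycloheptenone | CC(C)(C)[Si](C)(C)O[C@H]1CC(C)=CC(=O)[C@@]2(C)CC[C@@](O[Si](CC)(CC)CC)(C(C)C)[C@H]12
A3 | alternative 2 | 3-methylcyclopent-2-enone | CC1=CC(=O)CC1
A4 | alternative 2 | diisobutyl[1-(trimethylsilyl)vinyl]aluminium | C=C([Si](C)(C)C)[Al](CC(C)C)CC(C)C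
A5 | alternative 2 | 2-(2-methyl-1,3-dioxolan-2-yl)acetaldehyde | CC1(CC=O)OCCO1
A6 | alternative 2 | 2,3,3-trisubstituted cyclopentanone aldol | O[C@@H](CC1(C)OCCO1)[C@@H]2[C@@](C)(C(=C)[Si](C)(C)C)CCC2=O
A7 | alternative 3 | tertiary α-chloro methyl ketone with tethered (E,E)-diene and C4 triethylsilyl ether | CC(=O)C(C)(Cl)CC[C@@](O[Si](CC)(CC)CC)(C(C)C)/C=C/C=C/C
A8 | alternative 3 | bicyclic cyclohept-4-enone with C6=C7 and C8 methyl | C1=C[C@H](C)CC(=O)[C@@]2(C)CC[C@@](O[Si](CC)(CC)CC)(C(C)C)[C@H]12
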